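The numbers of this flask are those of an exercise; no experiment stands behind them.

A small charge of L had to compete with a large charge of E for the Q in this flask.

    Q + E → Q.E (k1 = 0.400 M⁻¹ s⁻¹)
    E + L + Z → L + J (k2 = 3760 M⁻² s⁻¹)
    Q + J ⇌ Q.J, settled at all times (K3 = 44 M⁻¹)
    Q + L → L + Z (k4 = 68.1 M⁻¹ s⁻¹)

Q 0.050 M; E 0.125 M; L 0.25 mM; time 20 min

- in percentages every species weighs as the Q in it: one Q.J counts as two
- for J the Q.J is counted in
- in an amount of J, one Q.J counts as one J
- the reaction counts as stopped when no species that holds the Q changes by six tenths of a point or more over the second half of the time
- run time (flask): 20 min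

* at 20 min, what has stopped the reaction, if anything has (it is still moving / E has run out first / no working catalyst is left / forward and back rates have come level / all of Q has reacted)
* conversion of Q at 20 min
* amount of J at 20 min, in percent of the Q charged

I reckoned the rate of loss of Q. Each of its two paths is pseudo-first-order in Q: E turns Q into Q.E, and L turns Q into Z. Z then takes one E on its way to J, so I counted one E lost per Q reacted. At the start:

E path 0.0500 s⁻¹ + L path 0.0170 s⁻¹ = 0.0670 s⁻¹

The L path held steady, since L is not consumed. The E path weakened as E fell, and I reckoned that a fall of E by the charge of Q slowed the total by a factor of 1.43. I took the E path at the midpoint of that fall, 0.0400 s⁻¹, and reckoned: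

L share = 0.0170 s⁻¹ / (0.0170 s⁻¹ + 0.0400 s⁻¹) = 29.9%

The L share is the part of reacted Q that goes through L, a selectivity. J binds Q as Q.J, and I put the further slowing of both paths alike at a factor of 1.66, which left the share as it was. With both factors the time constant became 35.2 s, much shorter than the run, which holds 34.1 time constants. I therefore committed to complete conversion, a stop through loss of Q, and J at the L share.

The forecast gave all of Q has reacted, conversion 100% and J 29.8%, on this ground: “The J share depends only on the branching ratio, not on sequestration”.

The simulation gave all of Q has reacted, conversion 100% and J 29.6%.

In the flask, Q.J held 0.892% at 2.00 min and 0% at 10.0 min. The J of this flask stood 0.30 percentage points below my L share and came to 59.3 turnovers per L. The neighbour flask was charged with 0.12 M of Q, which made E 1.04 equiv. For it, the same reckoning put the E path at 0.0260 s⁻¹ and the L share at 39.6%, or 190 turnovers. The neighbour flask gave J 41.1%, or 197 turnovers, with 4.1% of its E left.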